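## The problem

The target is a germacrane-type ten-membered carbocycle (C1–C10) fused across C6–C7 to an α-(acetoxymethyl)butenolide (ring oxygen on C6, C7=C11, lactone carbonyl C12, acetoxymethyl C13), with ketones at C1 and C3, a trans trisubstituted epoxide at C4(Me)–C5, a (Z)-4-acetoxy-3-methylbut-2-enoate on the C8 oxygen and a methyl stereocentre at C10. Its five stereocentres (4S,5R,6R,8R,10R) form two sets, C4/C5/C6 and C8/C10, which are separated by the sp2 carbon C7 and cannot control each other. In the first set C4 and C5 need reagent control and C6 can then be set from the epoxide; in the second, C8 and C10 are 1,3-related and are best set together in a small ring. The ten-membered ring has to be closed against transannular strain. Several groups will not survive rough treatment: the 1,3-diketone beside the epoxide (retro-Claisen cleavage, epimerisation at C10), the butenolide hydrogen on C6 (its removal opens the neighbouring epoxide), the two allylic acetates, and the (Z)-enoate, which can isomerise or lactonise once its γ-oxygen is free. The feature that opens the way to the key step is that C1 and the C8 oxygen are 1,4-related through C10 and C9, so that joining them gives a cis-α-methyl-γ-butyrolactone (O, C8, C9, C10, C1). Because C4 is quaternary, a methyl ketone at C3 can enolise only towards C2. With C12 held at the CH2 level (a 2,5-dihydrofuran), no acidic hydrogen is left next to the epoxide.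

## Retrosynthesis

**C12 oxidation state.** Target 43 is traced back to the 2,5-dihydrofuran 42 by removing the C12 carbonyl oxygen. Carrying the butenolide earlier would expose the acidic C6 hydrogen beside the epoxide in every basic step, so the C12–H oxidation is placed last. The forward step must oxidise the ring CH2 next to oxygen in preference to the hindered C6–H.

**Acyl groups.** Cutting the C13 acetate and the C8–O ester bond of 42 leads through silyl ether 40 to hydroxy diketone 32 and (Z)-4-acetoxy-3-methylbut-2-enoic acid 37. Acid 37 comes from 4-methylfuran-2(5H)-one 33, whose ring fixes the Z geometry. The side chain is introduced with its acetate already in place, because a free γ-hydroxy (Z)-enoate would lactonise and expel the C8 oxygen. The esterification must acylate the C8 oxygen and not the diketone. It is therefore run on the disodium salt 39 of purified 32, in which the diketone is masked as its anion and the C8 alkoxide is the only strong nucleophile.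

**C1–C2, the key cut.** Cutting C1–C2 of 32 and joining C1 to the C8 oxygen gives lactone methyl ketone 28. Compared with cuts at C2–C3, C3–C4 or C4–C5, this one removes the ring, the diketone and the free C8 hydroxyl in one move. It also stores C8 and C10 as a cis-disubstituted butyrolactone from the chiral pool. The forward reaction must enolise only the methyl ketone, close a ten-membered ring and be held on the product side; the second equivalent of base does the last by forming the diketonate.

**Dihydrofuran ring.** In 28 the O–C12 and C7=C11 bonds are cut together, leading via 27, 26, 25 and 24 to α-hydroxy ketone 19 and ethyl 2-(diethoxyphosphoryl)acrylate 22. This annulation gives the ring directly at the dihydrofuran level. A butenolide route would need a lactone reduction in the presence of the γ-lactone that the key step requires. The price is one ester-to-alcohol reduction, in which the lactone is reduced to the lactol 26 and re-oxidised together with the C3 carbinol (27 to 28).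

**C6–C7.** Cutting C6–C7 of 19 (after replacing the C7 carbonyl by a methylene group, 18) gives vinyl iodide 10 and epoxy aldehyde 17. The vinyl iodide acts as an acyl anion equivalent that tolerates the lactone, where a carbanion at C7 would eliminate the C8 oxygen. The forward addition must take the Felkin–Anh course so that C6 is set anti to the epoxide oxygen, as the target requires.

**Fragments.**
- Iodide 10 is traced through alkyne 9, aldehyde 8, alcohol 7, cis lactone 6 and methylene lactone 5 to silyl ether 2 and (R)-5-(hydroxymethyl)dihydrofuran-2(3H)-one 1.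
- Aldehyde 17 comes from epoxy alcohol 16 and allylic alcohol 15, made by carboalumination of silyl ether 12 of (S)-but-3-yn-2-ol 11. The asymmetric epoxidation sets C4 and C5.
- Reagent 22 comes from triethyl phosphonoacetate 20.
- Acid 37 comes from 33 through ester 36.

## Roads not taken

**Alternative 1:** The cut is at C2–C3 and O–C1. The open-chain aldoxime A1, with the butenolide and both esters in place, would be oxidised at its C3 oxime carbon to a nitrile oxide function, which adds to the C1=C2 vinyl group on C10 to give the isoxazoline-bridged macrocycle A2.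
- Merits: the cycloaddition is irreversible, needs no strong base, and tolerates the complete periphery. No late C–H oxidation is required. In these respects it is better than the chosen plan.
- Weak points: A2 still needs N–O cleavage and oxidation of the resulting carbinol next to the epoxide, in a molecule that then contains the base-sensitive butenolide. The dipole sits on the quaternary epoxide carbon, where dimerisation competes with a slow medium-ring closure. C8 and C10 must be set separately in an open chain.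
- Against this, the chosen plan closes the ring directly at the diketone level, frees the C8 hydroxyl in the same step, and takes C8 and C10 from one cis lactone.

**Alternative 2:** The cut is at C4–C5 and C4–O. The sulfonium salt A3 would be deprotonated at C4 by Cs2CO3, and the resulting carbanion would add to the C5 aldehyde and displace the sulfide, closing ring and epoxide to give the epoxy macrocycle A4.
- Merits: two bonds and two stereocentres in one mild operation, and no epoxide to carry through the synthesis.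
- Weak points: the carbanion is acyl-stabilised and fully substituted, so it adds sluggishly. C4 and C5 would be set only by the conformation of the closing ring. The aldehyde carbon sits on the doubly activated C6 of A3 and can epimerise under carbonate. A4 still needs enol ether hydrolysis and the C12 oxidation.
- The chosen plan sets C4/C5 by reagent control and C6 from them before the ring is closed. Alternative 2 is more convergent at the epoxide but gives up that control.

**Alternative 3:** The cut is at C3–C4. The ynal A5 would undergo nickel-mediated reductive coupling of the C3 aldehyde with the C4≡C5 alkyne (Ni(cod)2, a carbene ligand, Et3SiH) to give the ten-membered (E)-allylic silyl ether A6.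
- Merits: this type of macrocyclisation has the best precedent of all four ring closures, and here it is better than the chosen plan. It also fixes the alkene geometry needed for a later trans epoxide.
- Weak points: A6 is far from the target in oxidation state. It still needs two carbinol oxidations, a face-selective epoxidation on the ring, butenolide formation, and removal or exchange of five protecting groups. Regiochemistry at a methyl-substituted alkyne in a ten-membered closure is not assured.
- The chosen plan accepts a less precedented ring closure in return for a product (32) that is three steps from the target.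

Key step: step 20

Assumption: the C3 carbinol configuration carried from 11 is immaterial because C3 becomes the ketone in step 19, and the (S) series is drawn; lactols 26 and 27 are anomeric mixtures and 3 and 4 are C3 epimer mixtures.

## Route

Step 1
Reactants: 1 (5R)-5-(hydroxymethyl)dihydrofuran-2(3H)-one
Product: 2 (5R)-5-{[(tert-butyldiphenylsilyl)oxy]methyl}dihydrofuran-2(3H)-one
Conditions: tBuPh2SiCl, imidazole, CH2Cl2, 0 °C → rt
Reagents that add atoms: tert-butyl(chloro)diphenylsilane, CC(C)(C)[Si](Cl)(c1ccccc1)c1ccccc1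
Why: Standard silylation of a primary alcohol; the bulky silyl ether also serves as the face-directing group in step 3.

Step 2
Reactants: 2 (5R)-5-{[(tert-butyldiphenylsilyl)oxy]methyl}dihydrofuran-2(3H)-one
Product: 5 (5R)-5-{[(tert-butyldiphenylsilyl)oxy]methyl}-3-methylidenedihydrofuran-2(3H)-one, via Mannich base 3 (not isolated), via ammonium iodide 4 (not isolated)
Conditions: LiN(iPr)2, THF, −78 °C; CH2=NMe2+ I−, −78 °C → rt; MeI, MeOH, rt; aq. NaHCO3, CH2Cl2, rt
Reagents that add atoms: N,N-dimethylmethyleneiminium iodide, C=[N+](C)C.[I-]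
Why: Mannich reaction of the lactone enolate, quaternisation and E1cB loss of trimethylamine is the standard α-methylenation of γ-lactones; the C5 stereocentre is not involved.

Step 3
Reactants: 5 (5R)-5-{[(tert-butyldiphenylsilyl)oxy]methyl}-3-methylidenedihydrofuran-2(3H)-one
Product: 6 (3R,5R)-5-{[(tert-butyldiphenylsilyl)oxy]methyl}-3-methyldihydrofuran-2(3H)-one
Conditions: H2 (1 atm), Pd/C, EtOAc, rt
Reagents that add atoms: none
Why: Heterogeneous hydrogenation adds to the exocyclic alkene from the face opposite the silyloxymethyl arm, so the new methyl-bearing centre (C10 of the target) ends cis to it; this complements trans-selective enolate methylation.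

Step 4
Reactants: 6 (3R,5R)-5-{[(tert-butyldiphenylsilyl)oxy]methyl}-3-methyldihydrofuran-2(3H)-one
Product: 7 (3R,5R)-5-(hydroxymethyl)-3-methyldihydrofuran-2(3H)-one
Conditions: Bu4NF, AcOH, THF, 0 °C → rt
Reagents that add atoms: none
Why: Fluoride desilylation buffered with acetic acid, so that the liberated alkoxide neither epimerises C3 nor translactonises.

Step 5
Reactants: 7 (3R,5R)-5-(hydroxymethyl)-3-methyldihydrofuran-2(3H)-one
Product: 8 (2R,4R)-4-methyl-5-oxotetrahydrofuran-2-carbaldehyde
Conditions: Dess–Martin periodinane, CH2Cl2, 0 °C → rt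
Reagents that add atoms: none
Why: Mild non-basic oxidation of a primary alcohol to the α-oxygenated aldehyde without epimerisation; the aldehyde is used crude.

Step 6
Reactants: 8 (2R,4R)-4-methyl-5-oxotetrahydrofuran-2-carbaldehyde
Product: 9 (3R,5R)-5-ethynyl-3-methyldihydrofuran-2(3H)-one
Conditions: MeC(O)C(N2)P(O)(OMe)2, K2CO3, MeOH, 0 °C → rt
Reagents that add atoms: dimethyl (1-diazo-2-oxopropyl)phosphonate, CC(=O)C(=[N+]=[N-])P(=O)(OC)OC
Why: Ohira–Bestmann homologation converts the aldehyde into the terminal alkyne under carbonate conditions that are tolerated by α-oxygenated aldehydes; any methanolysed lactone closes again on mildly acidic work-up.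

Step 7
Reactants: 9 (3R,5R)-5-ethynyl-3-methyldihydrofuran-2(3H)-one
Product: 10 (3R,5R)-5-(1-iodoethenyl)-3-methyldihydrofuran-2(3H)-one
Conditions: NaI, Me3SiCl, H2O, MeCN, 0 °C → rt
Reagents that add atoms: sodium iodide, [Na+].[I-]
Why: Markovnikov hydroiodination of a terminal alkyne by HI generated in situ gives the 2-iodo-1-alkene, a lactone-compatible precursor of a C7 nucleophile.

Step 8
Reactants: 11 (2S)-but-3-yn-2-ol
Product: 12 tert-butyl{[(2S)-but-3-yn-2-yl]oxy}dimethylsilane
Conditions: tBuMe2SiCl, imidazole, CH2Cl2, rt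
Reagents that add atoms: tert-butyl(chloro)dimethylsilane, CC(C)(C)[Si](C)(C)Cl
Why: Routine silylation; the ether masks the future C3 ketone as a carbinol through the organometallic and reducing steps.

Step 9
Reactants: 12 tert-butyl{[(2S)-but-3-yn-2-yl]oxy}dimethylsilane
Product: 15 (2E,4S)-4-{[tert-butyl(dimethyl)silyl]oxy}-3-methylpent-2-en-1-ol, via alkenylalane 13 (not isolated), via aluminate 14 (not isolated)
Conditions: Me3Al, Cp2ZrCl2 (cat.), CH2Cl2, 0 °C → rt; nBuLi, THF, −78 °C; (CH2O)n, −78 °C → rt
Reagents that add atoms: trimethylaluminium, C[Al](C)C; paraformaldehyde (as formaldehyde), C=O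
Why: Zirconium-catalysed Negishi carboalumination adds methyl and aluminium syn across the alkyne (methyl to the internal carbon); the derived aluminate is hydroxymethylated with retention, giving the (E)-trisubstituted allylic alcohol with C6 trans to C3.

Step 10
Reactants: 15 (2E,4S)-4-{[tert-butyl(dimethyl)silyl]oxy}-3-methylpent-2-en-1-ol
Product: 16 {(2R,3S)-3-[(1S)-1-{[tert-butyl(dimethyl)silyl]oxy}ethyl]-3-methyloxiran-2-yl}methanol
Conditions: Ti(OiPr)4 (cat.), D-(−)-diisopropyl tartrate, tBuOOH, 4 Å MS, CH2Cl2, −20 °C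
Reagents that add atoms: tert-butyl hydroperoxide, CC(C)(C)OO
Why: Sharpless asymmetric epoxidation of an (E)-trisubstituted primary allylic alcohol; the unnatural tartrate delivers oxygen to the face that gives the (4S,5R) epoxide of the target under reagent control, and the remote silyloxy centre is not expected to override it.

Step 11
Reactants: 16 {(2R,3S)-3-[(1S)-1-{[tert-butyl(dimethyl)silyl]oxy}ethyl]-3-methyloxiran-2-yl}methanol
Product: 17 (2S,3S)-3-[(1S)-1-{[tert-butyl(dimethyl)silyl]oxy}ethyl]-3-methyloxirane-2-carbaldehyde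
Conditions: TEMPO (cat.), PhI(OAc)2, CH2Cl2, rt
Reagents that add atoms: none
Why: Oxoammonium oxidation of the primary epoxy alcohol to the epoxy aldehyde under near-neutral conditions that leave the epoxide and the silyl ether intact.

Step 12
Reactants: 10 (3R,5R)-5-(1-iodoethenyl)-3-methyldihydrofuran-2(3H)-one; 17 (2S,3S)-3-[(1S)-1-{[tert-butyl(dimethyl)silyl]oxy}ethyl]-3-methyloxirane-2-carbaldehyde
Product: 18 (3R,5R)-5-[(3R)-3-{(2R,3S)-3-[(1S)-1-{[tert-butyl(dimethyl)silyl]oxy}ethyl]-3-methyloxiran-2-yl}-3-hydroxyprop-1-en-2-yl]-3-methyldihydrofuran-2(3H)-one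
Conditions: CrCl2, NiCl2 (cat.), DMSO, rt
Reagents that add atoms: none
Why: Nozaki–Hiyama–Kishi coupling forms C6–C7 with a vinylchromium species that tolerates the lactone. The new C6 carbinol is set by Felkin–Anh addition anti to the epoxide C–O bond, reinforced by the C4 methyl cis to the aldehyde, which gives the erythro epoxy alcohol required by the target.

Step 13
Reactants: 18 (3R,5R)-5-[(3R)-3-{(2R,3S)-3-[(1S)-1-{[tert-butyl(dimethyl)silyl]oxy}ethyl]-3-methyloxiran-2-yl}-3-hydroxyprop-1-en-2-yl]-3-methyldihydrofuran-2(3H)-one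
Product: 19 (3R,5R)-5-[(2S)-2-{(2R,3S)-3-[(1S)-1-{[tert-butyl(dimethyl)silyl]oxy}ethyl]-3-methyloxiran-2-yl}-2-hydroxyacetyl]-3-methyldihydrofuran-2(3H)-one
Conditions: O3, CH2Cl2/MeOH, −78 °C; Me2S, −78 °C → rt
Reagents that add atoms: ozone, [O-][O+]=O
Why: Ozonolysis of the only alkene unmasks the C7 ketone and gives the α-hydroxy ketone needed for the annulation; the product is used without delay.

Step 14
Reactants: 20 triethyl phosphonoacetate
Product: 22 ethyl 2-(diethoxyphosphoryl)prop-2-enoate, via hydroxymethyl adduct 21 (not isolated)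
Conditions: (CH2O)n, piperidine (cat.), MeOH, reflux; TsOH (cat.), toluene, reflux
Reagents that add atoms: paraformaldehyde (as formaldehyde), C=O
Why: Knoevenagel-type hydroxymethylation of the phosphonoacetate followed by acid-catalysed dehydration is the established preparation of this Michael acceptor.

Step 15
Reactants: 19 (3R,5R)-5-[(2S)-2-{(2R,3S)-3-[(1S)-1-{[tert-butyl(dimethyl)silyl]oxy}ethyl]-3-methyloxiran-2-yl}-2-hydroxyacetyl]-3-methyldihydrofuran-2(3H)-one; 22 ethyl 2-(diethoxyphosphoryl)prop-2-enoate
Product: 24 ethyl (5R)-5-{(2R,3S)-3-[(1S)-1-{[tert-butyl(dimethyl)silyl]oxy}ethyl]-3-methyloxiran-2-yl}-4-[(2R,4R)-4-methyl-5-oxotetrahydrofuran-2-yl]-2,5-dihydrofuran-3-carboxylate, via phosphonate Michael adduct 23 (not isolated)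
Conditions: NaH (1.05 equiv), THF, 0 °C → rt
Reagents that add atoms: none
Why: Tandem oxa-Michael addition and intramolecular Horner–Wadsworth–Emmons olefination is the known route from α-hydroxy ketones to 2,5-dihydrofuran-3-carboxylates. It forms O–C12 and C7=C11 at the correct C12 oxidation level, and C6 is not touched because only its oxygen reacts.

Step 16
Reactants: 24 ethyl (5R)-5-{(2R,3S)-3-[(1S)-1-{[tert-butyl(dimethyl)silyl]oxy}ethyl]-3-methyloxiran-2-yl}-4-[(2R,4R)-4-methyl-5-oxotetrahydrofuran-2-yl]-2,5-dihydrofuran-3-carboxylate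
Product: 25 ethyl (5R)-5-{(2R,3R)-3-[(1S)-1-hydroxyethyl]-3-methyloxiran-2-yl}-4-[(2R,4R)-4-methyl-5-oxotetrahydrofuran-2-yl]-2,5-dihydrofuran-3-carboxylate
Conditions: Bu4NF, AcOH, THF, 0 °C → rt
Reagents that add atoms: none
Why: Buffered fluoride removes the secondary silyl ether before the reduction, so that the later silylation differentiates C13 from C3.

Step 17
Reactants: 25 ethyl (5R)-5-{(2R,3R)-3-[(1S)-1-hydroxyethyl]-3-methyloxiran-2-yl}-4-[(2R,4R)-4-methyl-5-oxotetrahydrofuran-2-yl]-2,5-dihydrofuran-3-carboxylate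
Product: 26 {(5R)-5-[(2R,3R)-3-[(1S)-1-hydroxyethyl]-3-methyloxiran-2-yl]-4-[(2R,4R)-5-hydroxy-4-methyltetrahydrofuran-2-yl]-2,5-dihydrofuran-3-yl}methanol
Conditions: iBu2AlH (5 equiv), CH2Cl2, −78 °C; aq. potassium sodium tartrate
Reagents that add atoms: none
Why: At −78 °C the aluminium hydride takes the conjugated ester to the allylic alcohol and stops at the lactol stage for the γ-lactone (stable tetrahedral aluminate). The lactone is thus reduced reversibly and restored in step 19.

Step 18
Reactants: 26 {(5R)-5-[(2R,3R)-3-[(1S)-1-hydroxyethyl]-3-methyloxiran-2-yl]-4-[(2R,4R)-5-hydroxy-4-methyltetrahydrofuran-2-yl]-2,5-dihydrofuran-3-yl}methanol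
Product: 27 (1S)-1-{(2R,3R)-3-[(2R)-4-({[tert-butyl(dimethyl)silyl]oxy}methyl)-3-[(2R,4R)-5-hydroxy-4-methyltetrahydrofuran-2-yl]-2,5-dihydrofuran-2-yl]-2-methyloxiran-2-yl}ethanol
Conditions: tBuMe2SiCl (1.1 equiv), imidazole, CH2Cl2, −20 → 0 °C
Reagents that add atoms: tert-butyl(chloro)dimethylsilane, CC(C)(C)[Si](C)(C)Cl
Why: The primary allylic hydroxyl is silylated much faster than the hindered secondary carbinol beside the quaternary epoxide carbon or the lactol hydroxyl.

Step 19
Reactants: 27 (1S)-1-{(2R,3R)-3-[(2R)-4-({[tert-butyl(dimethyl)silyl]oxy}methyl)-3-[(2R,4R)-5-hydroxy-4-methyltetrahydrofuran-2-yl]-2,5-dihydrofuran-2-yl]-2-methyloxiran-2-yl}ethanol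
Product: 28 (3R,5R)-5-[(2R)-2-[(2R,3S)-3-acetyl-3-methyloxiran-2-yl]-4-({[tert-butyl(dimethyl)silyl]oxy}methyl)-2,5-dihydrofuran-3-yl]-3-methyldihydrofuran-2(3H)-one
Conditions: (nPr4N)RuO4 (cat.), N-methylmorpholine N-oxide, 4 Å MS, CH2Cl2, rt
Reagents that add atoms: none
Why: Ley–Griffith oxidation converts the lactol to the lactone and the C3 carbinol to the methyl ketone in one neutral operation, giving the key-step precursor without touching the epoxide or the allylic ether.

Step 20
Reactants: 28 (3R,5R)-5-[(2R)-2-[(2R,3S)-3-acetyl-3-methyloxiran-2-yl]-4-({[tert-butyl(dimethyl)silyl]oxy}methyl)-2,5-dihydrofuran-3-yl]-3-methyldihydrofuran-2(3H)-one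
Product: 32 (4S,5R,6R,8R,10R)-13-{[tert-butyl(dimethyl)silyl]oxy}-4,5:6,12-diepoxy-8-hydroxygermacr-7(11)-ene-1,3-dione, via lithium enolate 29 (not isolated), via tetrahedral alkoxide 30 (not isolated), via dilithium salt 31 (not isolated)
Conditions: LiN(SiMe3)2 (2.2 equiv), THF (0.005 M), −78 → 0 °C; AcOH, −78 °C
Reagents that add atoms: none
Why: Proposed new method: the amide base removes a proton from the unhindered C2 methyl of the ketone (C4 is quaternary, so no other enolate of this ketone exists) to give 29, whose carbon attacks the lactone carbonyl C1 to give the bridged tetrahedral alkoxide 30, which collapses with loss of the C8 alkoxide; the second equivalent of base deprotonates the new 1,3-diketone to 31, which makes the acyl transfer irreversible and shields C2 and the C10 hydrogen. The closest known reaction types are the intermolecular ring-opening of lactones by ketone enolates, the Dieckmann condensation and the Baker–Venkataraman O-to-C acyl transfer; none has been shown for a ten-membered carbocycle. The one ring closed is the ten-membered carbocycle, by 10-exo-trig attack of C2 on C1, while the five-membered lactone opens. No stereocentre is formed; C8 and C10 are carried over from the cis lactone, and C10 is not epimerised because the diketone is deprotonated at C2 as soon as it forms. The step needs enolisation of the methyl ketone in preference to the tertiary lactone α-position C10, which the higher kinetic acidity and accessibility of the methyl group at −78 °C secure. It also needs ring closure to beat intermolecular acylation, which high dilution and the cis arrangement of the two arms on the C6–C7=C11 edge of the dihydrofuran favour. The dihydrofuran has no acidic hydrogen beside the epoxide. The cold acetic acid quench returns the neutral hydroxy diketone before retro-Claisen cleavage through the C8 alkoxide can set in.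

Step 21
Reactants: 33 4-methylfuran-2(5H)-one
Product: 36 4-methoxybenzyl (2Z)-4-acetoxy-3-methylbut-2-enoate, via potassium hydroxy-enoate 34 (not isolated), via hydroxy ester 35 (not isolated)
Conditions: KOH (1.0 equiv), H2O/MeOH, 0 °C, evaporate; 4-MeOC6H4CH2Cl, Bu4NI (cat.), DMF, rt; Ac2O, pyridine, 0 °C
Reagents that add atoms: potassium hydroxide, [K+].[OH-]; 4-methoxybenzyl chloride, COc1ccc(CCl)cc1; acetic anhydride, CC(=O)OC(C)=O
Why: Saponification of the butenolide keeps the Z geometry imposed by the ring; alkylating the carboxylate before acetylating the hydroxyl prevents relactonisation through a mixed anhydride.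

Step 22
Reactants: 36 4-methoxybenzyl (2Z)-4-acetoxy-3-methylbut-2-enoate
Product: 37 (2Z)-4-acetoxy-3-methylbut-2-enoic acid
Conditions: CF3CO2H, anisole, CH2Cl2, 0 °C
Reagents that add atoms: none
Why: Acidolysis of the 4-methoxybenzyl ester frees the acid without hydrolysing the acetate; a palladium-labile ester is avoided because the γ-acetoxy enoate is itself an allylic electrophile.

Step 23
Reactants: 32 (4S,5R,6R,8R,10R)-13-{[tert-butyl(dimethyl)silyl]oxy}-4,5:6,12-diepoxy-8-hydroxygermacr-7(11)-ene-1,3-dione; 37 (2Z)-4-acetoxy-3-methylbut-2-enoic acid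
Product: 40 (4S,5R,6R,8R,10R)-13-{[tert-butyl(dimethyl)silyl]oxy}-4,5:6,12-diepoxy-1,3-dioxogermacr-7(11)-en-8-yl (2Z)-4-acetoxy-3-methylbut-2-enoate, via acid chloride 38 (not isolated), via disodium salt 39 (not isolated)
Conditions: 37, (COCl)2, DMF (cat.), CH2Cl2, 0 °C → rt, concentrate; 32, NaN(SiMe3)2 (2.05 equiv), THF, −78 °C; 38 (1.0 equiv), −78 → −40 °C; AcOH, −78 °C
Reagents that add atoms: none
Why: O-acylation of a metal alkoxide by an acid chloride: the sodium amide turns purified 32 into the diketonate alkoxide 39, whose delocalised diketonate is a far weaker nucleophile than the C8 sodium alkoxide, so one equivalent of 38 acylates the hindered C8 oxygen at low temperature. With the diketone held as its anion the alkoxide cannot start a retro-Claisen cleavage, and the absence of a tertiary amine avoids vinylketene formation from 38, which would scramble the (Z)-alkene.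

Step 24
Reactants: 40 (4S,5R,6R,8R,10R)-13-{[tert-butyl(dimethyl)silyl]oxy}-4,5:6,12-diepoxy-1,3-dioxogermacr-7(11)-en-8-yl (2Z)-4-acetoxy-3-methylbut-2-enoate
Product: 42 (4S,5R,6R,8R,10R)-13-acetoxy-4,5:6,12-diepoxy-1,3-dioxogermacr-7(11)-en-8-yl (2Z)-4-acetoxy-3-methylbut-2-enoate, via C13 alcohol 41 (not isolated)
Conditions: HF·pyridine, pyridine, THF, 0 °C → rt; Ac2O, 0 °C
Reagents that add atoms: acetic anhydride, CC(=O)OC(C)=O
Why: Acidic fluoride removes the primary silyl ether without generating a basic alkoxide, and the alcohol is acetylated in the same flask; any enol acetate of the diketone is expected to be cleaved on bicarbonate work-up.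

Step 25
Reactants: 42 (4S,5R,6R,8R,10R)-13-acetoxy-4,5:6,12-diepoxy-1,3-dioxogermacr-7(11)-en-8-yl (2Z)-4-acetoxy-3-methylbut-2-enoate
Product: 43 (4S,5R,6R,8R,10R)-13-acetoxy-8-{[(2Z)-4-acetoxy-3-methylbut-2-enoyl]oxy}-4,5-epoxy-1,3-dioxogermacr-7(11)-en-12,6-olide
Conditions: CrO3, 3,5-dimethylpyrazole, CH2Cl2, −20 °C
Reagents that add atoms: chromium trioxide, O=[Cr](=O)=O
Why: Allylic oxidation of a 2,5-dihydrofuran to the butenolide with the hexavalent chromium–pyrazole complex; the C12 methylene is both allylic and next to the ring oxygen and is less hindered than the tertiary C6–H. The step is last so that the acidic butenolide hydrogen never meets base.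

## Compound list

1 | (5R)-5-(hydroxymethyl)dihydrofuran-2(3H)-one | OC[C@H]1CCC(=O)O1 | starting material
2 | (5R)-5-{[(tert-butyldiphenylsilyl)oxy]methyl}dihydrofuran-2(3H)-one | CC(C)(C)[Si](c1ccccc1)(c1ccccc1)OC[C@H]1CCC(=O)O1 | intermediate
3 | (5R)-5-{[(tert-butyldiphenylsilyl)oxy]methyl}-3-[(dimethylamino)methyl]dihydrofuran-2(3H)-one (C3 epimers) | CN(C)CC1C[C@H](CO[Si](c2ccccc2)(c2ccccc2)C(C)(C)C)OC1=O | intermediate
4 | {(5R)-5-{[(tert-butyldiphenylsilyl)oxy]methyl}-2-oxotetrahydrofuran-3-yl}methyl(trimethyl)ammonium iodide (C3 epimers) | C[N+](C)(C)CC1C[C@H](CO[Si](c2ccccc2)(c2ccccc2)C(C)(C)C)OC1=O.[I-] | intermediate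
5 | (5R)-5-{[(tert-butyldiphenylsilyl)oxy]methyl}-3-methylidenedihydrofuran-2(3H)-one | C=C1C[C@H](CO[Si](c2ccccc2)(c2ccccc2)C(C)(C)C)OC1=O | intermediate
6 | (3R,5R)-5-{[(tert-butyldiphenylsilyl)oxy]methyl}-3-methyldihydrofuran-2(3H)-one (cis) | C[C@@H]1C[C@H](CO[Si](c2ccccc2)(c2ccccc2)C(C)(C)C)OC1=O | intermediate
7 | (3R,5R)-5-(hydroxymethyl)-3-methyldihydrofuran-2(3H)-one | C[C@@H]1C[C@H](CO)OC1=O | intermediate
8 | (2R,4R)-4-methyl-5-oxotetrahydrofuran-2-carbaldehyde | C[C@@H]1C[C@H](C=O)OC1=O | intermediate
9 | (3R,5R)-5-ethynyl-3-methyldihydrofuran-2(3H)-one | C[C@@H]1C[C@H](C#C)OC1=O | intermediate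
10 | (3R,5R)-5-(1-iodoethenyl)-3-methyldihydrofuran-2(3H)-one | C[C@@H]1C[C@H](C(I)=C)OC1=O | intermediate
11 | (2S)-but-3-yn-2-ol | C[C@H](O)C#C | starting material
12 | tert-butyl{[(2S)-but-3-yn-2-yl]oxy}dimethylsilane | C[C@H](O[Si](C)(C)C(C)(C)C)C#C | intermediate
13 | [(1E,3S)-3-{[tert-butyl(dimethyl)silyl]oxy}-2-methylbut-1-en-1-yl]dimethylalane | C[C@H](O[Si](C)(C)C(C)(C)C)/C(C)=C/[Al](C)C | intermediate
14 | lithium butyl[(1E,3S)-3-{[tert-butyl(dimethyl)silyl]oxy}-2-methylbut-1-en-1-yl]dimethylaluminate | [Li+].C[C@H](O[Si](C)(C)C(C)(C)C)/C(C)=C/[Al-](C)(C)CCCC | intermediate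
15 | (2E,4S)-4-{[tert-butyl(dimethyl)silyl]oxy}-3-methylpent-2-en-1-ol | C[C@H](O[Si](C)(C)C(C)(C)C)/C(C)=C/CO | intermediate
16 | {(2R,3S)-3-[(1S)-1-{[tert-butyl(dimethyl)silyl]oxy}ethyl]-3-methyloxiran-2-yl}methanol | OC[C@H]1O[C@]1(C)[C@H](C)O[Si](C)(C)C(C)(C)C | intermediate
17 | (2S,3S)-3-[(1S)-1-{[tert-butyl(dimethyl)silyl]oxy}ethyl]-3-methyloxirane-2-carbaldehyde | O=C[C@H]1O[C@]1(C)[C@H](C)O[Si](C)(C)C(C)(C)C | intermediate
18 | (3R,5R)-5-[(3R)-3-{(2R,3S)-3-[(1S)-1-{[tert-butyl(dimethyl)silyl]oxy}ethyl]-3-methyloxiran-2-yl}-3-hydroxyprop-1-en-2-yl]-3-methyldihydrofuran-2(3H)-one | C[C@H](O[Si](C)(C)C(C)(C)C)[C@@]1(C)O[C@@H]1[C@H](O)C(=C)[C@H]1C[C@@H](C)C(=O)O1 | intermediate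
19 | (3R,5R)-5-[(2S)-2-{(2R,3S)-3-[(1S)-1-{[tert-butyl(dimethyl)silyl]oxy}ethyl]-3-methyloxiran-2-yl}-2-hydroxyacetyl]-3-methyldihydrofuran-2(3H)-one | C[C@H](O[Si](C)(C)C(C)(C)C)[C@@]1(C)O[C@@H]1[C@H](O)C(=O)[C@H]1C[C@@H](C)C(=O)O1 | intermediate
20 | triethyl phosphonoacetate | CCOC(=O)CP(=O)(OCC)OCC | starting material
21 | ethyl 2-(diethoxyphosphoryl)-3-hydroxypropanoate | CCOC(=O)C(CO)P(=O)(OCC)OCC | intermediate
22 | ethyl 2-(diethoxyphosphoryl)prop-2-enoate | CCOC(=O)C(=C)P(=O)(OCC)OCC | intermediate
23 | sodium salt of the oxa-Michael adduct of 19 and 22 (phosphonate carbanion; C6 ether of 19) | [Na+].C[C@H](O[Si](C)(C)C(C)(C)C)[C@@]1(C)O[C@@H]1[C@H](OC[C-](C(=O)OCC)P(=O)(OCC)OCC)C(=O)[C@H]1C[C@@H](C)C(=O)O1 | intermediate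
24 | ethyl (5R)-5-{(2R,3S)-3-[(1S)-1-{[tert-butyl(dimethyl)silyl]oxy}ethyl]-3-methyloxiran-2-yl}-4-[(2R,4R)-4-methyl-5-oxotetrahydrofuran-2-yl]-2,5-dihydrofuran-3-carboxylate | C[C@H](O[Si](C)(C)C(C)(C)C)[C@@]1(C)O[C@@H]1[C@@H]1OCC(C(=O)OCC)=C1[C@H]1C[C@@H](C)C(=O)O1 | intermediate
25 | ethyl (5R)-5-{(2R,3R)-3-[(1S)-1-hydroxyethyl]-3-methyloxiran-2-yl}-4-[(2R,4R)-4-methyl-5-oxotetrahydrofuran-2-yl]-2,5-dihydrofuran-3-carboxylate | C[C@H](O)[C@@]1(C)O[C@@H]1[C@@H]1OCC(C(=O)OCC)=C1[C@H]1C[C@@H](C)C(=O)O1 | intermediate
26 | {(5R)-5-[(2R,3R)-3-[(1S)-1-hydroxyethyl]-3-methyloxiran-2-yl]-4-[(2R,4R)-5-hydroxy-4-methyltetrahydrofuran-2-yl]-2,5-dihydrofuran-3-yl}methanol (lactol anomers) | C[C@H](O)[C@@]1(C)O[C@@H]1[C@@H]1OCC(CO)=C1[C@H]1C[C@@H](C)C(O)O1 | intermediate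
27 | (1S)-1-{(2R,3R)-3-[(2R)-4-({[tert-butyl(dimethyl)silyl]oxy}methyl)-3-[(2R,4R)-5-hydroxy-4-methyltetrahydrofuran-2-yl]-2,5-dihydrofuran-2-yl]-2-methyloxiran-2-yl}ethanol (lactol anomers) | C[C@H](O)[C@@]1(C)O[C@@H]1[C@@H]1OCC(CO[Si](C)(C)C(C)(C)C)=C1[C@H]1C[C@@H](C)C(O)O1 | intermediate
28 | (3R,5R)-5-[(2R)-2-[(2R,3S)-3-acetyl-3-methyloxiran-2-yl]-4-({[tert-butyl(dimethyl)silyl]oxy}methyl)-2,5-dihydrofuran-3-yl]-3-methyldihydrofuran-2(3H)-one | CC(=O)[C@@]1(C)O[C@@H]1[C@@H]2OCC(CO[Si](C)(C)C(C)(C)C)=C2[C@H]3C[C@@H](C)C(=O)O3 | intermediate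
29 | lithium C2 enolate of 28 | [Li+].C=C([O-])[C@@]1(C)O[C@@H]1[C@@H]2OCC(CO[Si](C)(C)C(C)(C)C)=C2[C@H]3C[C@@H](C)C(=O)O3 | intermediate
30 | lithium alkoxide of the C1 hemiketal bridged between C1 and the C8 oxygen (tetrahedral intermediate) | [Li+].CC(C)(C)[Si](C)(C)OCC1=C2[C@@H](OC1)[C@H]1O[C@]1(C)C(=O)CC3([O-])[C@H](C)C[C@H]2O3 | intermediate
31 | dilithium salt of 32 (C1–C3 diketonate and C8 alkoxide) | [Li+].[Li+].CC(C)(C)[Si](C)(C)OCC1=C2[C@@H](OC1)[C@H]1O[C@]1(C)C(=O)C=C([O-])[C@H](C)C[C@H]2[O-] | intermediate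
32 | (4S,5R,6R,8R,10R)-13-{[tert-butyl(dimethyl)silyl]oxy}-4,5:6,12-diepoxy-8-hydroxygermacr-7(11)-ene-1,3-dione | CC(C)(C)[Si](C)(C)OCC1=C2[C@@H](OC1)[C@H]1O[C@]1(C)C(=O)CC(=O)[C@H](C)C[C@H]2O | intermediate
33 | 4-methylfuran-2(5H)-one | CC1=CC(=O)OC1 | starting material
34 | potassium (2Z)-4-hydroxy-3-methylbut-2-enoate | [K+].[O-]C(=O)/C=C(/C)CO | intermediate
35 | 4-methoxybenzyl (2Z)-4-hydroxy-3-methylbut-2-enoate | COc1ccc(COC(=O)/C=C(/C)CO)cc1 | intermediate
36 | 4-methoxybenzyl (2Z)-4-acetoxy-3-methylbut-2-enoate | COc1ccc(COC(=O)/C=C(/C)COC(C)=O)cc1 | intermediate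
37 | (2Z)-4-acetoxy-3-methylbut-2-enoic acid | OC(=O)/C=C(/C)COC(C)=O | intermediate
38 | (2Z)-4-acetoxy-3-methylbut-2-enoyl chloride | ClC(=O)/C=C(/C)COC(C)=O | intermediate
39 | disodium salt of 32 (C1–C3 diketonate and C8 alkoxide) | [Na+].[Na+].CC(C)(C)[Si](C)(C)OCC1=C2[C@@H](OC1)[C@H]1O[C@]1(C)C(=O)C=C([O-])[C@H](C)C[C@H]2[O-] | intermediate
40 | (4S,5R,6R,8R,10R)-13-{[tert-butyl(dimethyl)silyl]oxy}-4,5:6,12-diepoxy-1,3-dioxogermacr-7(11)-en-8-yl (2Z)-4-acetoxy-3-methylbut-2-enoate | CC(C)(C)[Si](C)(C)OCC1=C2[C@@H](OC1)[C@H]1O[C@]1(C)C(=O)CC(=O)[C@H](C)C[C@H]2OC(=O)/C=C(/C)COC(C)=O | intermediate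
41 | (4S,5R,6R,8R,10R)-4,5:6,12-diepoxy-13-hydroxy-1,3-dioxogermacr-7(11)-en-8-yl (2Z)-4-acetoxy-3-methylbut-2-enoate | OCC1=C2[C@@H](OC1)[C@H]1O[C@]1(C)C(=O)CC(=O)[C@H](C)C[C@H]2OC(=O)/C=C(/C)COC(C)=O | intermediate
42 | (4S,5R,6R,8R,10R)-13-acetoxy-4,5:6,12-diepoxy-1,3-dioxogermacr-7(11)-en-8-yl (2Z)-4-acetoxy-3-methylbut-2-enoate | CC(=O)OCC1=C2[C@@H](OC1)[C@H]1O[C@]1(C)C(=O)CC(=O)[C@H](C)C[C@H]2OC(=O)/C=C(/C)COC(C)=O | intermediate
43 | (4S,5R,6R,8R,10R)-13-acetoxy-8-{[(2Z)-4-acetoxy-3-methylbut-2-enoyl]oxy}-4,5-epoxy-1,3-dioxogermacr-7(11)-en-12,6-olide | CC(=O)OCC1=C2[C@@H](OC1=O)[C@H]1O[C@]1(C)C(=O)CC(=O)[C@H](C)C[C@H]2OC(=O)/C=C(/C)COC(C)=O | target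

## Step count and least certain steps

Total: 25 steps. Longest linear sequence: 18 steps (1–7, 12, 13, 15–20, 23–25). Side branches: steps 8–11, step 14, steps 21–22.

**Step 20 (key step).** The most likely failures are that the ten-membered ring does not close in competition with intermolecular acylation, or that the acyl transfer reverses. The ring is strained and the equilibrium without the second deprotonation lies on the lactone side. Partial enolisation at C10 would also erode the cis lactone, and transannular opening of the epoxide by the released C8 alkoxide cannot be excluded.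

The fallback uses known chemistry that still forms C1–C2. It sets out from 25 and returns at 40. Dehydration of the C3 carbinol of 25 with bis[α,α-bis(trifluoromethyl)benzyloxy]diphenylsulfurane (only the methyl group carries β-hydrogens) gives the vinyl epoxide ester F1. iBu2AlH at −78 °C then gives the lactol alcohol F2, and tBuMe2SiCl with imidazole gives the silyl ether lactol F3. Hydroxylamine in pyridine opens the lactol to the aldoxime F4, with the C8 hydroxyl free. Oxidation of the oxime with NaOCl under high dilution generates the nitrile oxide at C1, which adds to the C2=C3 vinyl group (carbon to the terminal CH2, oxygen to C3); this intramolecular nitrile oxide cycloaddition gives the isoxazoline-bridged ten-membered ring F5. The C8 hydroxyl is acylated with 38 and pyridine to give the ester F6. Mo(CO)6 in wet acetonitrile cleaves the N–O bond and hydrolyses the imine to the β-hydroxy ketone F7, and Dess–Martin oxidation of its C3 carbinol gives 40.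

**Step 12.** Poor facial selectivity at C6 is possible, since Felkin control by an epoxide is moderate, as is reductive opening of the epoxy aldehyde by divalent chromium. The fallback sets out from 18 (as its mixture with the C6 epimer) and returns at 18: Dess–Martin oxidation gives the epoxy enone F8, and Zn(BH4)2 in ether at −20 °C then reduces it through a chelate between the ketone and the epoxide oxygen, which delivers the erythro alcohol. Here the C6 configuration is set by reduction instead of addition.

**Step 15.** Enolisation of the α-hydroxy ketone by the transient alkoxide or phosphonate anion could epimerise C6 or C8, and the olefination of a ketone flanked by two oxygenated centres could stall after the Michael addition. The fallback sets out from 18 and returns at 28, avoiding any ketone at C7. O-alkylation of 18 with 2-(bromomethyl)allyl tert-butyldimethylsilyl ether and Ag2O gives the diene ether F9. Ring-closing metathesis with the second-generation Hoveyda–Grubbs catalyst in toluene at 80 °C gives the bis-silyl dihydrofuran F10. Bu4NF with AcOH gives the diol F11, tBuMe2SiCl with imidazole converts its primary hydroxyl into the primary silyl ether F12, and (nPr4N)RuO4 with N-methylmorpholine N-oxide returns 28.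

**Step 23.** Competing acylation on the diketonate oxygen, Z to E isomerisation of the enoyl unit, or retro-Claisen cleavage of 32 during isolation and handling could lower the return. The free hydroxy diketone is the least stable compound of the route. The fallback sets out from 28 and returns at 40: the key step is not quenched, and 38 is instead added at −78 °C to the dilithium salt 31 as it is formed, so the C8 alkoxide is acylated in the same flask and 32 is never isolated.

**Step 25.** Oxidation could occur at the tertiary C6–H or at the enolisable C2 of the diketone instead of C12, because hexavalent chromium also attacks enols and three allylic positions are present. The fallback sets out from 42 and returns at 43: the diketone is masked with tBuMe2SiCl and imidazole in DMF as its enol silyl ether F13, the chromium trioxide–3,5-dimethylpyrazole oxidation is run on it to give the butenolide enol silyl ether F14, and HF·pyridine releases 43.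

## Further compounds

F1 | step 20 | ethyl (5R)-5-[(2R,3R)-3-ethenyl-3-methyloxiran-2-yl]-4-[(2R,4R)-4-methyl-5-oxotetrahydrofuran-2-yl]-2,5-dihydrofuran-3-carboxylate | C=C[C@@]1(C)O[C@@H]1[C@@H]1OCC(C(=O)OCC)=C1[C@H]1C[C@@H](C)C(=O)O1
F2 | step 20 | lactol alcohol from F1 (C13 hydroxymethyl, C1 lactol, C3 vinyl) | C=C[C@@]1(C)O[C@@H]1[C@@H]1OCC(CO)=C1[C@H]1C[C@@H](C)C(O)O1
F3 | step 20 | C13 tert-butyldimethylsilyl ether of F2 | C=C[C@@]1(C)O[C@@H]1[C@@H]1OCC(CO[Si](C)(C)C(C)(C)C)=C1[C@H]1C[C@@H](C)C(O)O1
F4 | step 20 | open-chain C1 aldoxime with free C8 hydroxyl and C3 vinyl group | C=C[C@@]1(C)O[C@@H]1[C@@H]1OCC(CO[Si](C)(C)C(C)(C)C)=C1[C@H](O)C[C@@H](C)C=NO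
F5 | step 20 | isoxazoline-bridged ten-membered ring (C1=N–O–C3, C2 methylene), free C8 hydroxyl, C3 epimers | CC(C)(C)[Si](C)(C)OCC1=C2[C@@H](OC1)[C@H]1O[C@]1(C)C3CC(=NO3)[C@H](C)C[C@H]2O
F6 | step 20 | C8 (2Z)-4-acetoxy-3-methylbut-2-enoate of F5 | CC(C)(C)[Si](C)(C)OCC1=C2[C@@H](OC1)[C@H]1O[C@]1(C)C3CC(=NO3)[C@H](C)C[C@H]2OC(=O)/C=C(/C)COC(C)=O
F7 | step 20 | C3 hydroxy C1 ketone from F6 (3-hydroxy analogue of 40, C3 epimers) | CC(C)(C)[Si](C)(C)OCC1=C2[C@@H](OC1)[C@H]1O[C@]1(C)C(O)CC(=O)[C@H](C)C[C@H]2OC(=O)/C=C(/C)COC(C)=O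
F8 | step 12 | epoxy enone, the C6 ketone of 18 | C[C@H](O[Si](C)(C)C(C)(C)C)[C@@]1(C)O[C@@H]1C(=O)C(=C)[C@H]1C[C@@H](C)C(=O)O1
F9 | step 15 | C6 2-({[tert-butyl(dimethyl)silyl]oxy}methyl)allyl ether of 18 | C[C@H](O[Si](C)(C)C(C)(C)C)[C@@]1(C)O[C@@H]1[C@H](OCC(=C)CO[Si](C)(C)C(C)(C)C)C(=C)[C@H]1C[C@@H](C)C(=O)O1
F10 | step 15 | bis-silyl dihydrofuran lactone (C3 and C13 silyl ethers) | C[C@H](O[Si](C)(C)C(C)(C)C)[C@@]1(C)O[C@@H]1[C@@H]1OCC(CO[Si](C)(C)C(C)(C)C)=C1[C@H]1C[C@@H](C)C(=O)O1
F11 | step 15 | dihydrofuran lactone diol (C3 and C13 hydroxyls) | C[C@H](O)[C@@]1(C)O[C@@H]1[C@@H]1OCC(CO)=C1[C@H]1C[C@@H](C)C(=O)O1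
F12 | step 15 | C13 tert-butyldimethylsilyl ether of F11 (C3 carbinol analogue of 28) | C[C@H](O)[C@@]1(C)O[C@@H]1[C@@H]1OCC(CO[Si](C)(C)C(C)(C)C)=C1[C@H]1C[C@@H](C)C(=O)O1
F0 | step 23 | none | none
F13 | step 25 | enol tert-butyldimethylsilyl ether of 42 at the C1–C3 diketone (one regioisomer drawn) | CC(=O)OCC1=C2[C@@H](OC1)[C@H]1O[C@]1(C)C(O[Si](C)(C)C(C)(C)C)=CC(=O)[C@H](C)C[C@H]2OC(=O)/C=C(/C)COC(C)=O
F14 | step 25 | butenolide from F13 (enol silyl ether of 43) | CC(=O)OCC1=C2[C@@H](OC1=O)[C@H]1O[C@]1(C)C(O[Si](C)(C)C(C)(C)C)=CC(=O)[C@H](C)C[C@H]2OC(=O)/C=C(/C)COC(C)=O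
A1 | alternative 1 | open-chain C3 aldoxime with the C1=C2 vinyl group on C10, butenolide and both esters in place | CC(=O)OCC1=C([C@@H](OC1=O)[C@H]1O[C@]1(C)C=NO)[C@@H](C[C@@H](C)C=C)OC(=O)/C=C(/C)COC(C)=O
A2 | alternative 1 | isoxazoline-bridged macrocycle | CC(=O)OCC1=C2[C@@H](OC1=O)[C@H]1O[C@]1(C)C3=NO[C@H](C3)[C@H](C)C[C@H]2OC(=O)/C=C(/C)COC(C)=O
A3 | alternative 2 | C4 tetrahydrothiophenium triflate with the C5 aldehyde on C6 of the dihydrofuran and the C1 methyl enol ether | CC(=O)OCC1=C([C@@H](OC1)C=O)[C@@H](C[C@@H](C)/C(OC)=C\C(=O)C(C)[S+]1CCCC1)OC(=O)/C=C(/C)COC(C)=O.[O-]S(=O)(=O)C(F)(F)F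
A4 | alternative 2 | trans-epoxy macrocycle with C1 methyl enol ether and dihydrofuran | CC(=O)OCC1=C2[C@@H](OC1)[C@H]1O[C@]1(C)C(=O)/C=C(OC)\[C@H](C)C[C@H]2OC(=O)/C=C(/C)COC(C)=O
A5 | alternative 3 | acyclic ynal with the C3 aldehyde and the C4≡C5 alkyne | O=CC[C@H](O[Si](C)(C)C(C)(C)C)[C@H](C)C[C@@H](OCc1ccc(OC)cc1)/C(=C(\CO[Si](C)(C)C(C)(C)C)C(=O)OC)[C@@H](O[Si](CC)(CC)CC)C#CC
A6 | alternative 3 | ten-membered (E)-allylic silyl ether | CC[Si](CC)(CC)O[C@@H]1C[C@H](O[Si](C)(C)C(C)(C)C)[C@H](C)C[C@@H](OCc2ccc(OC)cc2)/C(=C(\CO[Si](C)(C)C(C)(C)C)C(=O)OC)[C@@H](O[Si](CC)(CC)CC)/C=C1\C
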